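The oxocane is assembled on a tetrahydropyran-4-one template: ring O, C6 and C12 of the target are O1, C2 and C6 of the pyranone, C7 and C11 are its two α-carbons, and the ketone carbon is a temporary one-carbon bridge between them. One operation, aldol addition to (R)-glycidaldehyde followed by enolate opening of its epoxide, lays C8–C9–C10 across these α-carbons as ring A of a 3-oxabicyclo[3.3.1]nonan-9-one; C7 and C10 are set by relay from C6 and C12. Baeyer–Villiger oxidation, hydrolysis and decarboxylation then excise the bridge carbon, leaving oxygen on C7 and unveiling the eight-membered ring. The precursor is a regiodefined silyl enol ether of a trans-2,6-disubstituted pyranone.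

Key step: step 4

Remark: carbons are numbered along the C15 chain (C1 = alkyne CH, ring oxygen between C6 and C12) and the temporary bridge carbon is called Ck; the BINOL–titanium catalyst is assumed to direct Re-face attack with (R)-BINOL, as in the related allylation, the antipodal ligand being equally available.

Step 1
Reactants: 1 3-[(tert-butyldimethylsilyl)oxy]propanal; 2 Danishefsky's diene, (E)-1-methoxy-3-(trimethylsilyloxy)buta-1,3-diene
Product: 4 (S)-2-[2-(tert-butyldimethylsilyloxy)ethyl]-2,3-dihydro-4H-pyran-4-one, via silyl aldol adduct 3 (not isolated)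
Conditions: (R)-BINOL (20 mol %), Ti(OiPr)4 (10 mol %), 4 Å MS, Et2O, −20 °C; then CF3CO2H, CH2Cl2, 0 °C
Reagents that add atoms: none
Why: Catalytic asymmetric hetero-Diels–Alder reaction in its Mukaiyama aldol/cyclocondensation form, in which the BINOL–titanium Lewis acid shields one aldehyde face so that C6 is set by catalyst control and the acid then closes the ring with loss of methanol.

Step 2
Reactants: 4 (S)-2-[2-(tert-butyldimethylsilyloxy)ethyl]-2,3-dihydro-4H-pyran-4-one
Product: 5 (2S,6S)-2-[2-(tert-butyldimethylsilyloxy)ethyl]-4-(trimethylsilyloxy)-6-vinyl-3,6-dihydro-2H-pyran (2,6-trans)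
Conditions: CH2=CHMgBr, CuBr·SMe2 (10 mol %), Me3SiCl, THF, −78 °C; Et3N, cold NaHCO3 work-up, used crude
Reagents that add atoms: vinylmagnesium bromide C=C[Mg]Br; chlorotrimethylsilane C[Si](C)(C)Cl
Why: Copper-catalysed conjugate addition with in situ silylation, in which the vinyl group should enter axially on the half-chair anti to the C6 substituent (C12, 2,6-trans) and the enolate is trapped regiospecifically as the C11=Ck silyl enol ether.

Step 3
Reactants: 6 (S)-glycidol
Product: 7 (R)-oxirane-2-carbaldehyde, (R)-glycidaldehyde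
Conditions: Dess–Martin periodinane, NaHCO3, CH2Cl2, 0 °C → rt; filtered, dried and used as a solution
Reagents that add atoms: none
Why: Dess–Martin oxidation of the primary alcohol leaves the epoxide carbon untouched, the descriptor changing from S to R only through the priority rules.

Step 4
Reactants: 5 (2S,6S)-2-[2-(tert-butyldimethylsilyloxy)ethyl]-4-(trimethylsilyloxy)-6-vinyl-3,6-dihydro-2H-pyran; 7 (R)-glycidaldehyde
Product: 11 (1R,2S,4S,5R,6S,7R)-6-(tert-butyldimethylsilyloxy)-2-[2-(tert-butyldimethylsilyloxy)ethyl]-7-hydroxy-4-vinyl-3-oxabicyclo[3.3.1]nonan-9-one, via lithium enolate 8 (not isolated), via lithium aldolate 9 (not isolated), via silylated epoxy ketone 10 (not isolated)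
Conditions: MeLi (1.0 equiv), THF, 0 °C; −78 °C, 7; tBuMe2SiOTf (1.05 equiv), −78 °C; KN(SiMe3)2 (1.5 equiv), −78 → 0 °C; aq. NH4Cl
Reagents that add atoms: tert-butyldimethylsilyl trifluoromethanesulfonate CC(C)(C)[Si](C)(C)OS(=O)(=O)C(F)(F)F
Why: MeLi cleaves the silyl enol ether to the regiodefined lithium enolate, which adds to the aldehyde of 7 through a Zimmerman–Traxler chair (C10–C11 bond), the aldolate is capped in situ as its silyl ether, and KN(SiMe3)2 then deprotonates the only α-methylene (C7), whose enolate opens the epoxide at its terminal carbon C8 (C7–C8 bond). The closest known reaction types are the enolate aldol addition and the intramolecular enolate–epoxide alkylation, together an α,α′-annulation of a cyclic ketone to a bicyclo[3.3.1]nonan-9-one. Ring A (C7–C8–C9–C10–C11–Ck) closes in the 6-endo mode at the epoxide (a 6-enolexo alkylation) with C9 on the carbonyl side, boat-like, so that the breaking C8–O bond is anti to the incoming enolate, and should then relax to the chair with the C9 hydroxyl axial and hydrogen-bonded to the ring oxygen. C11 is set by axial attack anti to the pseudoaxial vinyl group on C12, C10 by the chair aldol transition state of the cyclic E-enolate (anti aldol) reinforced by Felkin–Anh addition to the epoxy aldehyde (matched pair), C9 comes unchanged from 7, and C7 is forced because the three-carbon bridge can span the two α-carbons only diaxially on the face opposite to the vinyl group. The step needs 1,2-addition to the aldehyde and not to the epoxide (secured at −78 °C), deprotonation at C7 and not at C11 (methylene against a hindered methine beside the silyloxy group) and 6-endo instead of 5-exo opening (unhindered terminal C8 against the internal carbon next to the silyloxy-bearing C10).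

Step 5
Reactants: 11 bicyclic ketone
Product: 13 (1R,2S,4S,5R,6S,7R)-6-(tert-butyldimethylsilyloxy)-2-[2-(tert-butyldimethylsilyloxy)ethyl]-7-hydroxy-4-vinyl-3,9-dioxabicyclo[3.3.2]decan-10-one, via trimethylsilyl ether 12 (not isolated)
Conditions: Me3SiOOSiMe3, Me3SiOTf (10 mol %), CH2Cl2, −40 → −20 °C; aq. citric acid, THF
Reagents that add atoms: bis(trimethylsilyl) peroxide C[Si](C)(C)OO[Si](C)(C)C
Why: Baeyer–Villiger oxidation under silyl peroxide conditions that spare the vinyl group, in which the more electron-rich bridgehead C7 should migrate (C11 is flanked by the oxygen-bearing C10 and C12) with retention, so that the new C7–O bond lies on the face the carbonyl occupied.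

Step 6
Reactants: 13 bridged lactone
Product: 14 (2S,3R,4S,5R,7R,8S)-4-(tert-butyldimethylsilyloxy)-8-[2-(tert-butyldimethylsilyloxy)ethyl]-5,7-dihydroxy-2-vinyloxocane-3-carboxylic acid
Conditions: LiOH, THF/H2O, 0 °C → rt; then 1 M HCl to pH 3–4, 0 °C
Reagents that add atoms: water O (delivered as aqueous lithium hydroxide [Li+].[OH-])
Why: Saponification of the bridged seven-membered lactone opens the bicycle to the oxocane without touching a stereocentre, and the C9 hydroxyl, trans to the carboxyl group, cannot close a γ-lactone.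

Step 7
Reactants: 14 hydroxy acid
Product: 15 (2S,3R,5R,6S,8R)-6-(tert-butyldimethylsilyloxy)-2-[2-(tert-butyldimethylsilyloxy)ethyl]-8-vinyloxocane-3,5-diol
Conditions: 9-mesityl-10-phenylacridinium tetrafluoroborate (5 mol %), (PhS)2 (10 mol %), iPr2NEt (20 mol %), CF3CH2OH, 450 nm LEDs, rt
Reagents that add atoms: none
Why: Photoredox hydrodecarboxylation, in which the excited acridinium oxidises the carboxylate, loss of CO2 gives the secondary C11 radical and hydrogen-atom transfer from thiophenol should quench it faster than it can rearrange through the neighbouring vinyl group, C11 becoming the ring methylene.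

Step 8
Reactants: 15 diol
Product: 16 (2S,3S,5S,6S,8R)-6-(tert-butyldimethylsilyloxy)-2-[2-(tert-butyldimethylsilyloxy)ethyl]-3,5-dichloro-8-vinyloxocane
Conditions: (n-C8H17)3P, CCl4, toluene, 70 °C
Reagents that add atoms: tetrachloromethane ClC(Cl)(Cl)Cl
Why: Double Appel chlorination, in which both alkoxyphosphonium ions are displaced by chloride in SN2 fashion so that C7 and C9 are inverted to the (7S,9S) configuration of the target.

Step 9
Reactants: 16 dichloride
Product: 18 (2R,4S,5S,7S,8S)-4-(tert-butyldimethylsilyloxy)-8-[2-(tert-butyldimethylsilyloxy)ethyl]-5,7-dichlorooxocane-2-carbaldehyde, via ozonide 17 (not isolated)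
Conditions: O3, CH2Cl2, −78 °C; PPh3, −78 °C → rt
Reagents that add atoms: ozone [O-][O+]=O
Why: Ozonolysis with reductive work-up cleaves the only C=C bond to the C13 aldehyde under neutral conditions that should not epimerise C12.

Step 10
Reactants: 18 aldehyde
Product: 19 (S)-1-[(2R,4S,5S,7S,8S)-4-(tert-butyldimethylsilyloxy)-8-[2-(tert-butyldimethylsilyloxy)ethyl]-5,7-dichlorooxocan-2-yl]propan-1-ol
Conditions: Et2Zn, Ti(OiPr)4, (1R,2R)-1,2-bis(trifluoromethanesulfonamido)cyclohexane (10 mol %), toluene, −20 °C; aq. NH4Cl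
Reagents that add atoms: diethylzinc CC[Zn]CC
Why: Catalyst-controlled asymmetric addition of diethylzinc under titanium bis-sulfonamide catalysis, in which the (1R,2R)-ligand should direct ethyl transfer to the Si face to give the (13S) carbinol, the sense that the Felkin–Anh preference of the α-alkoxy aldehyde also favours.

Step 11
Reactants: 19 alcohol
Product: 20 (2R,4S,5S,7S,8S)-2-[(R)-1-bromopropyl]-4-(tert-butyldimethylsilyloxy)-8-[2-(tert-butyldimethylsilyloxy)ethyl]-5,7-dichlorooxocane
Conditions: CBr4, (n-C8H17)3P, toluene, 70 °C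
Reagents that add atoms: tetrabromomethane BrC(Br)(Br)Br
Why: Appel bromination with SN2 inversion converts the (13S) alcohol into the (13R) bromide.

Step 12
Reactants: 20 bromide
Product: 21 (2R,4S,5S,7S,8S)-2-[(R)-1-bromopropyl]-5,7-dichloro-8-(2-hydroxyethyl)oxocan-4-ol
Conditions: HF·pyridine, pyridine, THF, 0 °C → rt
Reagents that add atoms: none
Why: Fluoride cleavage of both silyl ethers under acidic conditions, which avoid the alkoxide that would close an epoxide onto the C9 chloride.

Step 13
Reactants: 21 diol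
Product: 22 2-[(2S,3S,5S,6S,8R)-8-[(R)-1-bromopropyl]-3,5-dichloro-6-hydroxyoxocan-2-yl]acetaldehyde
Conditions: TEMPO (10 mol %), PhI(OAc)2, CH2Cl2, rt
Reagents that add atoms: none
Why: Oxoammonium (TEMPO) oxidation is selective for the primary alcohol over the hindered secondary C10 alcohol and is neutral enough to spare the β-alkoxy aldehyde.

Step 14
Reactants: 22 hydroxy aldehyde
Product: 23 (E)-4-[(2S,3S,5S,6S,8R)-8-[(R)-1-bromopropyl]-3,5-dichloro-6-hydroxyoxocan-2-yl]but-2-enal
Conditions: Ph3P=CHCHO, toluene, 60 °C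
Reagents that add atoms: (triphenylphosphoranylidene)acetaldehyde O=CC=P(c1ccccc1)(c1ccccc1)c1ccccc1
Why: Wittig olefination with a stabilised ylide should give the (E)-enal and adds C2 and C3.

Step 15
Reactants: 23 hydroxy enal
Product: 24 (2R,4S,5S,7S,8S)-2-[(R)-1-bromopropyl]-5,7-dichloro-8-[(E)-4-oxobut-2-en-1-yl]oxocan-4-yl acetate
Conditions: Ac2O, pyridine, DMAP (cat.), CH2Cl2, 0 °C
Reagents that add atoms: acetic anhydride CC(=O)OC(C)=O
Why: DMAP-catalysed acetylation of the C10 alcohol, placed before the basic last step so that no alkoxide is formed next to the C9 chloride.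

Step 16
Reactants: 24 acetoxy enal
Product: 27 (2R,4S,5S,7S,8S)-2-[(R)-1-bromopropyl]-5,7-dichloro-8-[(E)-pent-2-en-4-yn-1-yl]oxocan-4-yl acetate (target), via lithium alkoxide adduct 25 (not isolated), via diazoalkene 26 (not isolated)
Conditions: Me3SiCHN2, LiN(iPr)2, THF, −78 °C; then 24, −78 → 0 °C; aq. NH4Cl
Reagents that add atoms: trimethylsilyldiazomethane C[Si](C)(C)C=[N+]=[N-]
Why: Colvin homologation, in which lithiated trimethylsilyldiazomethane adds to the aldehyde at −78 °C faster than to the acetate, Peterson-type elimination gives the diazoalkene, and loss of N2 with 1,2-hydride shift of the alkylidene carbene should deliver the terminal alkyne with the E-alkene intact.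

Compound list
1 | 3-[(tert-butyldimethylsilyl)oxy]propanal | CC(C)(C)[Si](C)(C)OCCC=O | starting material
2 | Danishefsky's diene, (E)-1-methoxy-3-(trimethylsilyloxy)buta-1,3-diene | CO/C=C/C(=C)O[Si](C)(C)C | starting material
3 | (S,E)-7-(tert-butyldimethylsilyloxy)-1-methoxy-5-(trimethylsilyloxy)hept-1-en-3-one | CO/C=C/C(=O)C[C@@H](O[Si](C)(C)C)CCO[Si](C)(C)C(C)(C)C | intermediate (not isolated)
4 | (S)-2-[2-(tert-butyldimethylsilyloxy)ethyl]-2,3-dihydro-4H-pyran-4-one | CC(C)(C)[Si](C)(C)OCC[C@@H]1OC=CC(=O)C1 | intermediate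
5 | (2S,6S)-2-[2-(tert-butyldimethylsilyloxy)ethyl]-4-(trimethylsilyloxy)-6-vinyl-3,6-dihydro-2H-pyran | CC(C)(C)[Si](C)(C)OCC[C@@H]1O[C@@H](C=C)C=C(O[Si](C)(C)C)C1 | intermediate
6 | (S)-glycidol | OC[C@H]1CO1 | starting material
7 | (R)-glycidaldehyde | O=C[C@H]1CO1 | intermediate
8 | lithium enolate of the trans-2,6-disubstituted pyranone (C11=Ck) | CC(C)(C)[Si](C)(C)OCC[C@@H]1O[C@@H](C=C)C=C(O[Li])C1 | intermediate (not isolated)
9 | lithium aldolate (C11 side chain trans to vinyl, C10 alkoxide, C8–C9 epoxide) | CC(C)(C)[Si](C)(C)OCC[C@@H]1O[C@@H](C=C)[C@H]([C@H](O[Li])[C@H]2CO2)C(=O)C1 | intermediate (not isolated)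
10 | silylated epoxy ketone (C10 tert-butyldimethylsilyl ether of 9) | CC(C)(C)[Si](C)(C)OCC[C@@H]1O[C@@H](C=C)[C@H]([C@H](O[Si](C)(C)C(C)(C)C)[C@H]2CO2)C(=O)C1 | intermediate (not isolated)
11 | (1R,2S,4S,5R,6S,7R)-6-(tert-butyldimethylsilyloxy)-2-[2-(tert-butyldimethylsilyloxy)ethyl]-7-hydroxy-4-vinyl-3-oxabicyclo[3.3.1]nonan-9-one | CC(C)(C)[Si](C)(C)OCC[C@@H]1O[C@@H](C=C)[C@@H]2[C@H](O[Si](C)(C)C(C)(C)C)[C@H](O)C[C@H]1C2=O | intermediate
12 | C9 trimethylsilyl ether of lactone 13 | CC(C)(C)[Si](C)(C)OCC[C@@H]1O[C@@H](C=C)[C@@H]2[C@H](O[Si](C)(C)C(C)(C)C)[C@H](O[Si](C)(C)C)C[C@H]1OC2=O | intermediate (not isolated)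
13 | (1R,2S,4S,5R,6S,7R)-6-(tert-butyldimethylsilyloxy)-2-[2-(tert-butyldimethylsilyloxy)ethyl]-7-hydroxy-4-vinyl-3,9-dioxabicyclo[3.3.2]decan-10-one | CC(C)(C)[Si](C)(C)OCC[C@@H]1O[C@@H](C=C)[C@@H]2[C@H](O[Si](C)(C)C(C)(C)C)[C@H](O)C[C@H]1OC2=O | intermediate
14 | (2S,3R,4S,5R,7R,8S)-4-(tert-butyldimethylsilyloxy)-8-[2-(tert-butyldimethylsilyloxy)ethyl]-5,7-dihydroxy-2-vinyloxocane-3-carboxylic acid | CC(C)(C)[Si](C)(C)OCC[C@@H]1O[C@@H](C=C)[C@@H](C(=O)O)[C@H](O[Si](C)(C)C(C)(C)C)[C@H](O)C[C@H]1O | intermediate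
15 | (2S,3R,5R,6S,8R)-6-(tert-butyldimethylsilyloxy)-2-[2-(tert-butyldimethylsilyloxy)ethyl]-8-vinyloxocane-3,5-diol | CC(C)(C)[Si](C)(C)OCC[C@@H]1O[C@@H](C=C)C[C@H](O[Si](C)(C)C(C)(C)C)[C@H](O)C[C@H]1O | intermediate
16 | (2S,3S,5S,6S,8R)-6-(tert-butyldimethylsilyloxy)-2-[2-(tert-butyldimethylsilyloxy)ethyl]-3,5-dichloro-8-vinyloxocane | CC(C)(C)[Si](C)(C)OCC[C@@H]1O[C@@H](C=C)C[C@H](O[Si](C)(C)C(C)(C)C)[C@@H](Cl)C[C@@H]1Cl | intermediate
17 | 1,2,4-trioxolane (ozonide) of 16 at the vinyl group | CC(C)(C)[Si](C)(C)OCC[C@@H]1O[C@@H](C2OOCO2)C[C@H](O[Si](C)(C)C(C)(C)C)[C@@H](Cl)C[C@@H]1Cl | intermediate (not isolated)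
18 | (2R,4S,5S,7S,8S)-4-(tert-butyldimethylsilyloxy)-8-[2-(tert-butyldimethylsilyloxy)ethyl]-5,7-dichlorooxocane-2-carbaldehyde | CC(C)(C)[Si](C)(C)OCC[C@@H]1O[C@@H](C=O)C[C@H](O[Si](C)(C)C(C)(C)C)[C@@H](Cl)C[C@@H]1Cl | intermediate
19 | (S)-1-[(2R,4S,5S,7S,8S)-4-(tert-butyldimethylsilyloxy)-8-[2-(tert-butyldimethylsilyloxy)ethyl]-5,7-dichlorooxocan-2-yl]propan-1-ol | CC(C)(C)[Si](C)(C)OCC[C@@H]1O[C@@H]([C@@H](O)CC)C[C@H](O[Si](C)(C)C(C)(C)C)[C@@H](Cl)C[C@@H]1Cl | intermediate
20 | (2R,4S,5S,7S,8S)-2-[(R)-1-bromopropyl]-4-(tert-butyldimethylsilyloxy)-8-[2-(tert-butyldimethylsilyloxy)ethyl]-5,7-dichlorooxocane | CC(C)(C)[Si](C)(C)OCC[C@@H]1O[C@@H]([C@H](Br)CC)C[C@H](O[Si](C)(C)C(C)(C)C)[C@@H](Cl)C[C@@H]1Cl | intermediate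
21 | (2R,4S,5S,7S,8S)-2-[(R)-1-bromopropyl]-5,7-dichloro-8-(2-hydroxyethyl)oxocan-4-ol | OCC[C@@H]1O[C@@H]([C@H](Br)CC)C[C@H](O)[C@@H](Cl)C[C@@H]1Cl | intermediate
22 | 2-[(2S,3S,5S,6S,8R)-8-[(R)-1-bromopropyl]-3,5-dichloro-6-hydroxyoxocan-2-yl]acetaldehyde | O=CC[C@@H]1O[C@@H]([C@H](Br)CC)C[C@H](O)[C@@H](Cl)C[C@@H]1Cl | intermediate
23 | (E)-4-[(2S,3S,5S,6S,8R)-8-[(R)-1-bromopropyl]-3,5-dichloro-6-hydroxyoxocan-2-yl]but-2-enal | O=C/C=C/C[C@@H]1O[C@@H]([C@H](Br)CC)C[C@H](O)[C@@H](Cl)C[C@@H]1Cl | intermediate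
24 | (2R,4S,5S,7S,8S)-2-[(R)-1-bromopropyl]-5,7-dichloro-8-[(E)-4-oxobut-2-en-1-yl]oxocan-4-yl acetate | O=C/C=C/C[C@@H]1O[C@@H]([C@H](Br)CC)C[C@H](OC(C)=O)[C@@H](Cl)C[C@@H]1Cl | intermediate
25 | lithium alkoxide adduct of 24 with lithiated trimethylsilyldiazomethane | C[Si](C)(C)C(=[N+]=[N-])C(O[Li])/C=C/C[C@@H]1O[C@@H]([C@H](Br)CC)C[C@H](OC(C)=O)[C@@H](Cl)C[C@@H]1Cl | intermediate (not isolated)
26 | diazoalkene from 25 by loss of lithium trimethylsilanolate | [N-]=[N+]=C=C/C=C/C[C@@H]1O[C@@H]([C@H](Br)CC)C[C@H](OC(C)=O)[C@@H](Cl)C[C@@H]1Cl | intermediate (not isolated)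
27 | (2R,4S,5S,7S,8S)-2-[(R)-1-bromopropyl]-5,7-dichloro-8-[(E)-pent-2-en-4-yn-1-yl]oxocan-4-yl acetate, chain descriptors (6S,7S,9S,10S,12R,13R) | C#C/C=C/C[C@@H]1O[C@@H]([C@H](Br)CC)C[C@H](OC(C)=O)[C@@H](Cl)C[C@@H]1Cl | target

Total step count: 16. Longest linear sequence: 15 steps (steps 1, 2 and 4–16 from aldehyde 1; the glycidaldehyde branch joins at step 4).

Steps most likely to fail

Step 4. After the aldol addition the C7 enolate may fail to open the epoxide at C8 through the boat-like 6-endo arrangement: attack at the internal carbon (5-exo), retro-aldol cleavage, or β-elimination of the ring oxygen on warming could win. The fallback separates the two bond formations and replaces the epoxide opening by a halide alkylation that has no such geometric demand. It sets out from the silylated epoxy ketone 10, isolated by quenching before the base is added. MgI2 in Et2O at −40 °C should open the epoxide at the terminal carbon to the iodohydrin F1. Et3SiOTf and 2,6-lutidine give its triethylsilyl ether F2. KN(SiMe3)2 in THF (−78 → −20 °C) then closes ring A by 6-exo-tet alkylation of the C7 enolate with the primary iodide, giving the bicyclic ketone with a C9 triethylsilyl ether F3. Selective removal of the triethylsilyl group (pyridinium p-toluenesulfonate, MeOH, 0 °C) returns to the route at 11.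

Step 5. The Criegee rearrangement may proceed with competing migration of C11, since the electronic bias rests on one additional β-oxygen substituent only, and would then give the regioisomeric lactone. The fallback replaces peroxide oxygen insertion by a nitrogen insertion whose regiochemistry is fixed by oxime geometry. It sets out from ketone 11. NH2OH·HCl and NaOAc in EtOH give the oxime; the geometric isomer with N–O anti to C7, oxime F4, is separated and the other is re-equilibrated with acid and recycled. Selective O-sulfonylation (TsCl, Et3N, CH2Cl2, 0 °C) gives the oxime tosylate F5. Beckmann rearrangement in aqueous dioxane at 60 °C moves the anti carbon C7 to nitrogen with retention and gives the bridged lactam F6. N-Nitrosation (NOBF4, pyridine, MeCN, −20 °C) gives the N-nitrosolactam F7, whose thermal nitrosoamide rearrangement (hexane, 50 °C) should expel N2 and form the C7–O bond with retention, returning to the route at lactone 13.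

Step 8. After the first alkoxyphosphonium ion forms, elimination, attack by the second hydroxyl or participation of the ring oxygen may outrun chloride, and the displacement at C9 beside the bulky C10 silyl ether may stall. The fallback separates activation from displacement. It sets out from diol 15: chloromethanesulfonyl chloride and pyridine (CH2Cl2, 0 °C) give the bis(chloromethanesulfonate) F8, and LiCl in DMF at 60 °C should displace both sulfonates with inversion, returning to the route at dichloride 16.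

Further compounds
F1 | step 4 | iodohydrin from 10 (C8 iodide, C9 hydroxyl, C10 tert-butyldimethylsilyl ether, monocyclic ketone) | CC(C)(C)[Si](C)(C)OCC[C@@H]1O[C@@H](C=C)[C@H]([C@H](O[Si](C)(C)C(C)(C)C)[C@H](O)CI)C(=O)C1
F2 | step 4 | C9 triethylsilyl ether of F1 | CC(C)(C)[Si](C)(C)OCC[C@@H]1O[C@@H](C=C)[C@H]([C@H](O[Si](C)(C)C(C)(C)C)[C@H](O[Si](CC)(CC)CC)CI)C(=O)C1
F3 | step 4 | C9 triethylsilyl ether of bicyclic ketone 11 | CC(C)(C)[Si](C)(C)OCC[C@@H]1O[C@@H](C=C)[C@@H]2[C@H](O[Si](C)(C)C(C)(C)C)[C@H](O[Si](CC)(CC)CC)C[C@H]1C2=O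
F4 | step 5 | oxime of 11 with N–O anti to C7 | CC(C)(C)[Si](C)(C)OCC[C@@H]1O[C@@H](C=C)[C@@H]2[C@H](O[Si](C)(C)C(C)(C)C)[C@H](O)C[C@H]1/C2=N/O
F5 | step 5 | O-tosyl oxime of 11 | CC(C)(C)[Si](C)(C)OCC[C@@H]1O[C@@H](C=C)[C@@H]2[C@H](O[Si](C)(C)C(C)(C)C)[C@H](O)C[C@H]1/C2=N/OS(=O)(=O)c1ccc(C)cc1
F6 | step 5 | bridged lactam (C7–NH–C(=O)–C11) | CC(C)(C)[Si](C)(C)OCC[C@@H]1O[C@@H](C=C)[C@@H]2[C@H](O[Si](C)(C)C(C)(C)C)[C@H](O)C[C@H]1NC2=O
F7 | step 5 | N-nitroso derivative of lactam F6 | CC(C)(C)[Si](C)(C)OCC[C@@H]1O[C@@H](C=C)[C@@H]2[C@H](O[Si](C)(C)C(C)(C)C)[C@H](O)C[C@H]1N(N=O)C2=O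
F8 | step 8 | C7,C9-bis(chloromethanesulfonate) of diol 15 | CC(C)(C)[Si](C)(C)OCC[C@@H]1O[C@@H](C=C)C[C@H](O[Si](C)(C)C(C)(C)C)[C@H](OS(=O)(=O)CCl)C[C@H]1OS(=O)(=O)CCl
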